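**Plan**
- Cuts: C8–C9 (dihydrofuran carbon to the first side-chain carbon), the C11=C12 and C11'=C12' double bonds on either side of a C10 trienedial, and C5–O1 plus C6–C7 of the bicyclic end.
- Enabling feature: C8 lies in the 2,5-dihydrofuran ring between ring oxygen O1 and the C6=C7 double bond. A C8 acetate therefore ionizes to a furan-like allyl oxocarbenium ion (O1=C8–C7=C6). Its other terminus C6 is buried between quaternary C1 and C5, so an alkenyl nucleophile can only enter at C8.
- Forward order: actinol supplies the cyclohexane ring; Negishi coupling adds C7–C8; iodolactonization/elimination builds the butenolide ring; reduction gives the lactol acetate; C8–C9 alkenylation with a C4 boryl phosphonate follows; Horner–Wadsworth–Emmons union with a C25 aldehyde (cyclohexene-end C15 ylide + C10 dialdehyde) and desilylation finish the route.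
- Stereochemistry: C3 comes from (4R,6R)-actinol; C5 is relayed from C3 by trans-diaxial iodolactonization; C8 is set by a chiral boronate (reagent control); C3'/C6' come from a trans-selective enone reduction plus lipase resolution; C9=C10 comes from syn-hydroboration, the other new double bonds from olefination with thermal equilibration.

Key step: step 10

Remark: carotenoid numbering is used throughout (ring carbons C1–C6 with C5 carrying CH3 and O1, chain C7–C15, primed numbers for the cyclohexene half); the lipase of step 14 is assumed to acylate the (3'S,6'S) antipode.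

**Step 1**
Reactants: 1 (4R,6R)-4-hydroxy-2,2,6-trimethylcyclohexan-1-one
Product: 2 (4R,6R)-4-(tert-butyldimethylsilyloxy)-2,2,6-trimethylcyclohexan-1-one
Conditions: TBSCl, imidazole, DMF, rt
Reagents that add atoms: tert-butyldimethylsilyl chloride, CC(C)(C)[Si](C)(C)Cl
Why: Imidazole-promoted O-silylation of the secondary alcohol masks the C3 hydroxyl for the strong-base and organometallic steps and leaves both stereocentres untouched.

**Step 2**
Reactants: 2 silyl ether ketone
Product: 3 (4R)-4-(tert-butyldimethylsilyloxy)-2,6,6-trimethylcyclohex-1-en-1-yl trifluoromethanesulfonate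
Conditions: LiN(iPr)2, THF, −78 °C; then PhNTf2, −78 °C → rt
Reagents that add atoms: N-phenylbis(trifluoromethanesulfonimide), O=S(=O)(N(c1ccccc1)S(=O)(=O)C(F)(F)F)C(F)(F)F
Why: Enolate formation and O-triflation (enol triflate synthesis) can occur only toward C5, the sole enolizable α-carbon because C1 is quaternary, so a single tetrasubstituted C5=C6 triflate should form while the C5 centre is erased on purpose and C3 is kept.

**Step 3**
Reactants: 3 enol triflate
Product: 4 ethyl 2-[(4R)-4-(tert-butyldimethylsilyloxy)-2,6,6-trimethylcyclohex-1-en-1-yl]acetate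
Conditions: BrZnCH2CO2Et, Pd2(dba)3 (cat.), 2-dicyclohexylphosphino-2',4',6'-triisopropylbiphenyl (cat.), THF, 60 °C
Reagents that add atoms: (2-ethoxy-2-oxoethyl)zinc bromide, CCOC(=O)C[Zn]Br
Why: Negishi cross-coupling of the Reformatsky-type zinc ester enolate with the alkenyl triflate should form C6–C7 and leave the ester β,γ to the tetrasubstituted C5=C6 double bond, with no new stereocentre.

**Step 4**
Reactants: 4 ethyl ester
Product: 5 2-[(4R)-4-(tert-butyldimethylsilyloxy)-2,6,6-trimethylcyclohex-1-en-1-yl]acetic acid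
Conditions: LiOH, THF/MeOH/H2O, rt; then 1 M HCl to pH 4
Reagents that add atoms: lithium hydroxide, [Li+].[OH-]
Why: Ester saponification followed by mild acidification should free the acid without cleaving the silyl ether or moving the double bond.

**Step 5**
Reactants: 5 β,γ-unsaturated acid
Product: 6 (3aR,6S,7aR)-6-(tert-butyldimethylsilyloxy)-3a-iodo-4,4,7a-trimethylhexahydro-1-benzofuran-2(3H)-one
Conditions: I2, NaHCO3, MeCN, 0 °C → rt, dark
Reagents that add atoms: iodine, II
Why: Iodolactonization through the iodonium ion of C5=C6 should close the γ-lactone at C5 (preferred to the strained spiro β-lactone under reversible conditions) by trans-diaxial opening of the half-chair that keeps C3–OTBS equatorial, so the new C5–O bond is anti to iodine on C6 and trans to the C3 oxygen, which is the (5R) configuration.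

**Step 6**
Reactants: 6 iodolactone
Product: 7 (6S,7aR)-6-(tert-butyldimethylsilyloxy)-4,4,7a-trimethyl-5,6,7,7a-tetrahydro-1-benzofuran-2(4H)-one (O-silyl loliolide)
Conditions: DBU, toluene, 80 °C
Reagents that add atoms: none
Why: Base-induced dehydroiodination (E2/E1cB, the C7 hydrogens being α to the lactone carbonyl) should give the butenolide, and only toward C7 because C1 and C5 carry no hydrogen, with no stereocentre affected.

**Step 7**
Reactants: 7 butenolide
Product: 9 (6S,7aR)-6-(tert-butyldimethylsilyloxy)-4,4,7a-trimethyl-2,4,5,6,7,7a-hexahydro-1-benzofuran-2-yl acetate (both C8 epimers), via diisobutylaluminium lactolate 8 (not isolated)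
Conditions: iBu2AlH, CH2Cl2, −78 °C; then pyridine, 4-(dimethylamino)pyridine, Ac2O, −78 → −20 °C
Reagents that add atoms: acetic anhydride, CC(=O)OC(C)=O
Why: Low-temperature 1,2-reduction of the butenolide stops at the aluminium hemiacetal, which is acetylated in the same flask (reductive acetylation of a lactone), while quaternary C5 rules out dehydration to a furan and the C8 epimer mixture is harmless because C8 becomes planar in step 10.

**Step 8**
Reactants: 10 1-bromobut-2-yne
Product: 11 diethyl but-2-yn-1-ylphosphonate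
Conditions: P(OEt)3 (neat), 120 °C
Reagents that add atoms: triethyl phosphite, CCOP(OCC)OCC
Why: Michaelis–Arbuzov reaction at the primary propargylic bromide (SN2 at CH2) should give the propargylic phosphonate.

**Step 9**
Reactants: 11 alkynyl phosphonate
Product: 13 dicyclohexyl [(2Z)-4-(diethoxyphosphoryl)but-2-en-2-yl]boronate (boron trans to the CH2P group), via alkenyl(dicyclohexyl)borane 12 (not isolated)
Conditions: (c-C6H11)2BH, THF, 0 °C → rt; then Me3NO (2 equiv), 0 °C → rt
Reagents that add atoms: dicyclohexylborane, B(C1CCCCC1)C1CCCCC1; trimethylamine N-oxide, C[N+](C)(C)[O-]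
Why: Syn hydroboration of the internal alkyne by the bulky dialkylborane should place boron on the methyl-bearing carbon (less hindered and remote from the phosphonomethyl group), and amine-oxide oxidation of the two B–cyclohexyl bonds (faster than B–alkenyl) gives the dialkoxy boronate with boron trans to CH2P, the geometry that becomes (9E) in the target.

**Step 10**
Reactants: 9 lactol acetate; 13 alkenylboronate (1.5 equiv)
Product: 14 diethyl {(2E)-3-[(2S,6S,7aR)-6-(tert-butyldimethylsilyloxy)-4,4,7a-trimethyl-2,4,5,6,7,7a-hexahydro-1-benzofuran-2-yl]but-2-en-1-yl}phosphonate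
Conditions: Yb(OTf)3 (cat.), threo-4-(dibenzylamino)-2,3-dihydroxy-4-oxobutanoic acid (cat.) of the enantiomeric series that gives the (8S) product, 4 Å molecular sieves, EtOAc, −40 → −20 °C
Reagents that add atoms: none
Why: Yb(OTf)3 ionizes the C8–OAc bond of 9 to the allyl oxocarbenium ion O1=C8–C7=C6, while boronate 13 exchanges its cyclohexyloxy groups for the chiral hydroxy acid and takes up acetate to give a tetracoordinate boronate that hands its alkenyl carbon C9 to C8 inside the ion pair with retention of the C9=C10 geometry. The closest known reaction type is the hydroxy acid/lanthanide triflate-catalysed addition of alkenylboronates to cyclic allylic acetals (2-alkoxy-2H-chromenes), a Petasis-type alkenylation of an oxocarbenium ion. No ring is closed. The new stereocentre C8 is set (S) by the chiral boronate (reagent control), because the two faces of the planar cation differ only by the axial C5 methyl group against the ring methylene C4 and the substrate is expected to be nearly unbiased; the acid must direct attack syn to the C5 methyl group and its sense of induction has to be established in the first run. The step needs regioselectivity for C8 over C6, which is secured by C6 lying between the quaternary carbons C1 and C5, and it needs a cation that cannot eliminate, which is secured by the absence of any hydrogen on C1, C5 or C6.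

**Step 11**
Reactants: 15 (±)-α-ionone
Product: 16 ethyl (2E,4E)-3-methyl-5-(2,6,6-trimethylcyclohex-2-en-1-yl)penta-2,4-dienoate (racemic)
Conditions: (EtO)2P(O)CH2CO2Et, NaH, THF, 0 °C → reflux
Reagents that add atoms: triethyl phosphonoacetate, CCOC(=O)CP(=O)(OCC)OCC
Why: Horner–Wadsworth–Emmons olefination of the methyl ketone should give mainly the (2E)-dienoate, the minor (2Z) isomer being removed by chromatography, and it leaves the ring stereocentre untouched.

**Step 12**
Reactants: 16 dienoate
Product: 17 ethyl (2E,4E)-3-methyl-5-(2,6,6-trimethyl-4-oxocyclohex-2-en-1-yl)penta-2,4-dienoate (racemic)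
Conditions: t-BuOOH, Rh2(cap)4 (cap = caprolactamate, cat.), K2CO3, CH2Cl2, rt
Reagents that add atoms: tert-butyl hydroperoxide, CC(C)(C)OO
Why: Dirhodium-carboxamidate-catalysed allylic oxidation should convert the only allylic ring methylene (C3') into the enone carbonyl, since the tertiary C6'–H cannot give a ketone.

**Step 13**
Reactants: 17 enone
Product: 18 ethyl (2E,4E)-5-[(1RS,4RS)-4-hydroxy-2,6,6-trimethylcyclohex-2-en-1-yl]-3-methylpenta-2,4-dienoate (racemic trans alcohol)
Conditions: NaBH4, CeCl3·7H2O, MeOH, −20 °C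
Reagents that add atoms: none
Why: Luche 1,2-reduction should deliver hydride to the C3' carbonyl from the face opposite the axial C1' methyl group, which is the face of the pseudoaxial C6' side chain, so the 3',6'-trans alcohol is expected as the main diastereomer and the dienoate is not reduced.

**Step 14**
Reactants: 18 racemic trans alcohol
Product: 19 ethyl (2E,4E)-5-[(1R,4R)-4-hydroxy-2,6,6-trimethylcyclohex-2-en-1-yl]-3-methylpenta-2,4-dienoate
Conditions: vinyl acetate, lipase from Burkholderia cepacia (lipase PS, immobilized), t-BuOMe, 30 °C, to just beyond half conversion; chromatography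
Reagents that add atoms: none
Why: Lipase-catalysed transesterification (enzymatic kinetic resolution) should acetylate the (3'S,6'S) antipode, whose carbinol has the spatial arrangement that lipases accept in hydroxylated cyclohexene end groups, so the (3'R,6'R) alcohol remains and is separated from the acetate.

**Step 15**
Reactants: 19 (1R,4R) hydroxy ester
Product: 20 (2E,4E)-5-[(1R,4R)-4-hydroxy-2,6,6-trimethylcyclohex-2-en-1-yl]-3-methylpenta-2,4-dien-1-ol
Conditions: iBu2AlH (3.3 equiv), CH2Cl2, −78 °C; aq. potassium sodium tartrate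
Reagents that add atoms: none
Why: 1,2-Reduction of the conjugated ester by the aluminium hydride should give the allylic alcohol with both stereocentres and both double-bond geometries intact.

**Step 16**
Reactants: 20 diol
Product: 22 [(2E,4E)-5-[(1R,4R)-4-hydroxy-2,6,6-trimethylcyclohex-2-en-1-yl]-3-methylpenta-2,4-dien-1-yl]triphenylphosphonium chloride, via allylic chloride 21 (not isolated)
Conditions: MsCl (1.05 equiv), 2,4,6-collidine, LiCl, DMF, 0 °C; then PPh3, rt
Reagents that add atoms: lithium chloride, [Li+].[Cl-]; triphenylphosphine, c1ccc(cc1)P(c1ccccc1)c1ccccc1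
Why: Chemoselective mesylation of the primary dienylic alcohol, chloride displacement and SN2 quaternization of PPh3 (phosphonium salt formation) run under non-acidic conditions, which keeps the acid-labile allylic C3' hydroxyl from ionizing.

**Step 17**
Reactants: 22 phosphonium chloride; 23 (2E,4E,6E)-2,7-dimethylocta-2,4,6-trienedial (3 equiv)
Product: 24 (2E,4E,6E,8E,10E,12E)-13-[(1R,4R)-4-hydroxy-2,6,6-trimethylcyclohex-2-en-1-yl]-2,7,11-trimethyltrideca-2,4,6,8,10,12-hexaenal
Conditions: KOtBu, THF, −20 → 0 °C, ylide added to 23; then n-heptane, 80 °C, dark, argon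
Reagents that add atoms: none
Why: Wittig olefination of the semi-stabilized allylic ylide with an excess of the symmetrical dialdehyde should give the mono-adduct, and heating equilibrates the new C11'=C12' bond to E.

**Step 18**
Reactants: 14 bicyclic phosphonate; 24 C25 hydroxy aldehyde
Product: 25 (3S,5R,8S,3'R,6'R)-3-(tert-butyldimethylsilyloxy)-5,8-epoxy-5,8-dihydro-β,ε-caroten-3'-ol
Conditions: KOtBu (2.2 equiv), THF, −40 → 0 °C, base added to the mixture of 14 and 24, dark, argon; then n-heptane, 80 °C
Reagents that add atoms: none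
Why: Horner–Wadsworth–Emmons olefination of the allylic phosphonate anion, generated in the presence of the aldehyde so that its standing concentration stays low, should form C11=C12 mainly E (the hindered Z isomer is equilibrated thermally) and tolerates the potassium alkoxide of the free C3' hydroxyl.

**Step 19**
Reactants: 25 silyl ether
Product: 26 (3S,5R,8S,3'R,6'R)-5,8-epoxy-5,8-dihydro-β,ε-carotene-3,3'-diol
Conditions: Bu4NF, THF, 0 °C → rt, dark, argon
Reagents that add atoms: none
Why: Fluoride-mediated desilylation under non-acidic conditions should free the C3 hydroxyl without epimerizing the acid-labile C8 centre or isomerizing the polyene.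

**Compound list**
1 | (4R,6R)-4-hydroxy-2,2,6-trimethylcyclohexan-1-one (trans-actinol) | O=C1C(C)(C)C[C@H](O)C[C@H]1C | starting material
2 | (4R,6R)-4-(tert-butyldimethylsilyloxy)-2,2,6-trimethylcyclohexan-1-one | O=C1C(C)(C)C[C@H](O[Si](C)(C)C(C)(C)C)C[C@H]1C | intermediate
3 | (4R)-4-(tert-butyldimethylsilyloxy)-2,6,6-trimethylcyclohex-1-en-1-yl trifluoromethanesulfonate | CC1=C(OS(=O)(=O)C(F)(F)F)C(C)(C)C[C@H](O[Si](C)(C)C(C)(C)C)C1 | intermediate
4 | ethyl 2-[(4R)-4-(tert-butyldimethylsilyloxy)-2,6,6-trimethylcyclohex-1-en-1-yl]acetate | CC1=C(CC(=O)OCC)C(C)(C)C[C@H](O[Si](C)(C)C(C)(C)C)C1 | intermediate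
5 | 2-[(4R)-4-(tert-butyldimethylsilyloxy)-2,6,6-trimethylcyclohex-1-en-1-yl]acetic acid | CC1=C(CC(=O)O)C(C)(C)C[C@H](O[Si](C)(C)C(C)(C)C)C1 | intermediate
6 | (3aR,6S,7aR)-6-(tert-butyldimethylsilyloxy)-3a-iodo-4,4,7a-trimethylhexahydro-1-benzofuran-2(3H)-one | O=C1C[C@@]2(I)C(C)(C)C[C@H](O[Si](C)(C)C(C)(C)C)C[C@@]2(C)O1 | intermediate
7 | (6S,7aR)-6-(tert-butyldimethylsilyloxy)-4,4,7a-trimethyl-5,6,7,7a-tetrahydro-1-benzofuran-2(4H)-one | O=C1C=C2C(C)(C)C[C@H](O[Si](C)(C)C(C)(C)C)C[C@@]2(C)O1 | intermediate
8 | diisobutylaluminium lactolate of 7 (C8 epimers, not isolated) | CC(C)C[Al](CC(C)C)OC1C=C2C(C)(C)C[C@H](O[Si](C)(C)C(C)(C)C)C[C@@]2(C)O1 | intermediate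
9 | (6S,7aR)-6-(tert-butyldimethylsilyloxy)-4,4,7a-trimethyl-2,4,5,6,7,7a-hexahydro-1-benzofuran-2-yl acetate (C8 epimers) | CC(=O)OC1C=C2C(C)(C)C[C@H](O[Si](C)(C)C(C)(C)C)C[C@@]2(C)O1 | intermediate
10 | 1-bromobut-2-yne | CC#CCBr | starting material
11 | diethyl but-2-yn-1-ylphosphonate | CC#CCP(=O)(OCC)OCC | intermediate
12 | diethyl [(2Z)-3-(dicyclohexylboranyl)but-2-en-1-yl]phosphonate (not isolated) | C1CCCCC1B(C1CCCCC1)/C(C)=C/CP(=O)(OCC)OCC | intermediate
13 | dicyclohexyl [(2Z)-4-(diethoxyphosphoryl)but-2-en-2-yl]boronate | C1CCCCC1OB(OC1CCCCC1)/C(C)=C/CP(=O)(OCC)OCC | intermediate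
14 | diethyl {(2E)-3-[(2S,6S,7aR)-6-(tert-butyldimethylsilyloxy)-4,4,7a-trimethyl-2,4,5,6,7,7a-hexahydro-1-benzofuran-2-yl]but-2-en-1-yl}phosphonate | CCOP(=O)(OCC)C/C=C(\C)[C@@H]1C=C2C(C)(C)C[C@H](O[Si](C)(C)C(C)(C)C)C[C@@]2(C)O1 | intermediate
15 | (±)-α-ionone, (3E)-4-(2,6,6-trimethylcyclohex-2-en-1-yl)but-3-en-2-one | CC(=O)/C=C/C1C(C)=CCCC1(C)C | starting material
16 | ethyl (2E,4E)-3-methyl-5-(2,6,6-trimethylcyclohex-2-en-1-yl)penta-2,4-dienoate (racemic) | CCOC(=O)/C=C(C)/C=C/C1C(C)=CCCC1(C)C | intermediate
17 | ethyl (2E,4E)-3-methyl-5-(2,6,6-trimethyl-4-oxocyclohex-2-en-1-yl)penta-2,4-dienoate (racemic) | CCOC(=O)/C=C(C)/C=C/C1C(C)=CC(=O)CC1(C)C | intermediate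
18 | ethyl (2E,4E)-5-[(1RS,4RS)-4-hydroxy-2,6,6-trimethylcyclohex-2-en-1-yl]-3-methylpenta-2,4-dienoate (racemate, both antipodes written) | CC1=C[C@H](O)CC(C)(C)[C@H]1/C=C/C(C)=C/C(=O)OCC.CC1=C[C@@H](O)CC(C)(C)[C@@H]1/C=C/C(C)=C/C(=O)OCC | intermediate
19 | ethyl (2E,4E)-5-[(1R,4R)-4-hydroxy-2,6,6-trimethylcyclohex-2-en-1-yl]-3-methylpenta-2,4-dienoate | CC1=C[C@H](O)CC(C)(C)[C@H]1/C=C/C(C)=C/C(=O)OCC | intermediate
20 | (2E,4E)-5-[(1R,4R)-4-hydroxy-2,6,6-trimethylcyclohex-2-en-1-yl]-3-methylpenta-2,4-dien-1-ol | CC1=C[C@H](O)CC(C)(C)[C@H]1/C=C/C(C)=C/CO | intermediate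
21 | (1R,4R)-4-[(1E,3E)-5-chloro-3-methylpenta-1,3-dien-1-yl]-3,5,5-trimethylcyclohex-2-en-1-ol (not isolated) | CC1=C[C@H](O)CC(C)(C)[C@H]1/C=C/C(C)=C/CCl | intermediate
22 | [(2E,4E)-5-[(1R,4R)-4-hydroxy-2,6,6-trimethylcyclohex-2-en-1-yl]-3-methylpenta-2,4-dien-1-yl]triphenylphosphonium chloride | CC1=C[C@H](O)CC(C)(C)[C@H]1/C=C/C(C)=C/C[P+](c1ccccc1)(c1ccccc1)c1ccccc1.[Cl-] | intermediate
23 | (2E,4E,6E)-2,7-dimethylocta-2,4,6-trienedial | O=C/C(C)=C/C=C/C=C(C)/C=O | starting material
24 | (2E,4E,6E,8E,10E,12E)-13-[(1R,4R)-4-hydroxy-2,6,6-trimethylcyclohex-2-en-1-yl]-2,7,11-trimethyltrideca-2,4,6,8,10,12-hexaenal | CC1=C[C@H](O)CC(C)(C)[C@H]1/C=C/C(C)=C/C=C/C(C)=C/C=C/C=C(C)/C=O | intermediate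
25 | (3S,5R,8S,3'R,6'R)-3-(tert-butyldimethylsilyloxy)-5,8-epoxy-5,8-dihydro-β,ε-caroten-3'-ol | CC1=C[C@H](O)CC(C)(C)[C@H]1/C=C/C(C)=C/C=C/C(C)=C/C=C/C=C(C)/C=C/C=C(\C)[C@@H]1C=C2C(C)(C)C[C@H](O[Si](C)(C)C(C)(C)C)C[C@@]2(C)O1 | intermediate
26 | (3S,5R,8S,3'R,6'R)-5,8-epoxy-5,8-dihydro-β,ε-carotene-3,3'-diol | CC1=C[C@H](O)CC(C)(C)[C@H]1/C=C/C(C)=C/C=C/C(C)=C/C=C/C=C(C)/C=C/C=C(\C)[C@@H]1C=C2C(C)(C)C[C@H](O)C[C@@]2(C)O1 | target

**Step count and risks**
Total steps: 19. Longest linear sequence: 10 steps (steps 1–7, 10, 18, 19).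

Step 10, poor facial selectivity at C8: the chiral boronate may discriminate only weakly between the two nearly equivalent faces of the cation, or be mismatched with the substrate, and alkenyl transfer from the α-methyl boronate may be slow. The fallback gives up kinetic control. It sets out from 9 and 13, which are united with Yb(OTf)3 alone to give 14 together with its C8 epimer, diethyl {(2E)-3-[(2R,6S,7aR)-6-(tert-butyldimethylsilyloxy)-4,4,7a-trimethyl-2,4,5,6,7,7a-hexahydro-1-benzofuran-2-yl]but-2-en-1-yl}phosphonate F1. The two are separated on base-washed silica. F1 is re-equilibrated with a trace of pyridinium p-toluenesulfonate in CH2Cl2 (reversible opening of the C8–O1 bond through the pentadienyl cation, the known acid epimerization of 5,8-epoxy end groups) and recycled. The fallback comes back to the route at 14.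

Step 18, ring opening by the carbanion: the phosphonate-stabilized allyl anion carries charge on C9 and may expel the ring oxygen from C8 (vinylogous β-elimination), and the new double bond may form with mixed geometry. The fallback changes the order of bond construction so that no carbanion is ever generated next to the dihydrofuran. It sets out from 13 and 24, which are joined first by Horner–Wadsworth–Emmons olefination (KOtBu, THF) to the polyenyl boronate dicyclohexyl [(3'R,6'R)-3'-hydroxy-9-apo-ε-caroten-9-yl]boronate F2. F2 is then coupled with acetate 9 under the conditions of step 10, so that C8–C9 is made last. The fallback comes back to the route at 25.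

Step 3, sluggish coupling at the hindered triflate: oxidative addition and transmetalation at the tetrasubstituted triflate next to the gem-dimethyl carbon may be slow, leading to reduction of the triflate and self-condensation of the zinc enolate. The fallback builds C6–C7 by carbonyl addition instead. It sets out from ketone 2, which takes up the Reformatsky reagent from ethyl bromoacetate and zinc to give the β-hydroxy ester ethyl 2-[(4R,6R)-4-(tert-butyldimethylsilyloxy)-1-hydroxy-2,2,6-trimethylcyclohexyl]acetate F3 (configuration at the carbinol carbon irrelevant). Dehydration with SOCl2/pyridine and equilibration with NaOEt to the tetrasubstituted endocyclic alkene lead back to the route at 4.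

**Further compounds**
F1 | step 10 | diethyl {(2E)-3-[(2R,6S,7aR)-6-(tert-butyldimethylsilyloxy)-4,4,7a-trimethyl-2,4,5,6,7,7a-hexahydro-1-benzofuran-2-yl]but-2-en-1-yl}phosphonate | CCOP(=O)(OCC)C/C=C(\C)[C@H]1C=C2C(C)(C)C[C@H](O[Si](C)(C)C(C)(C)C)C[C@@]2(C)O1
F2 | step 18 | dicyclohexyl [(3'R,6'R)-3'-hydroxy-9-apo-ε-caroten-9-yl]boronate (all-E, boron on C9 trans to C11) | CC1=C[C@H](O)CC(C)(C)[C@H]1/C=C/C(C)=C/C=C/C(C)=C/C=C/C=C(C)/C=C/C=C(\C)B(OC1CCCCC1)OC1CCCCC1
F3 | step 3 | ethyl 2-[(4R,6R)-4-(tert-butyldimethylsilyloxy)-1-hydroxy-2,2,6-trimethylcyclohexyl]acetate | CCOC(=O)CC1(O)C(C)(C)C[C@H](O[Si](C)(C)C(C)(C)C)C[C@H]1C
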